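**Strategy.** Ring B (labdane numbering) becomes a Diels–Alder retron once its C7=C8 enoic acid is read as the carbonylated enol of an 8-ketone. The isomeric C8=C9 enol ether is the adduct of a C7=C8–C9=C10 diene and a C5=C6 dienophile. Because C5–C10 is the A/B fusion bond, the C1–C4 tether closes ring A in the same event. The precursor is the acyclic (E)-enal/2-methoxydiene 20, in which a removable formyl group on C6 activates the dienophile. A chiral oxazaborolidinium catalyst should fold it into the trans-decalin, fixing C5 and C10; acid work-up sets C9. Decarbonylation, enol triflate carbonylation and acylation finish the synthesis.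

Key step: step 16

Assumption 1: atom numbers are labdane numbers (C1–C10 decalin, C11–C16 side chain, C17 carboxyl carbon, C20 angular methyl); α/β refer to the usual labdane drawing (10-methyl β).
Assumption 2: the facial sense of the catalyst in step 16 is taken from the formyl C–H···O binding model; the first experiment settles the choice of enantiomer.

**Side-chain fragment (C11–C16)**

Step 1
Reactants: 1 4-(tert-butyldimethylsilyloxy)but-1-yne
Product: 3 (E)-5-(tert-butyldimethylsilyloxy)-3-methylpent-2-en-1-ol, via alkenylalane 2 (not isolated)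
Conditions: Me3Al, Cp2ZrCl2 (cat.), CH2Cl2, 0 °C to rt; then n-BuLi, THF, −78 °C; (CH2O)n, rt
Reagents that add atoms: trimethylaluminium C[Al](C)C; formaldehyde (from paraformaldehyde) C=O
Why: Negishi zirconium-catalysed syn-carboalumination places methyl and aluminium cis on the terminal alkyne, and hydroxymethylation of the derived alanate with retention fixes the (E)-trisubstituted C13=C14 olefin.

Step 2
Reactants: 3 (E)-5-(tert-butyldimethylsilyloxy)-3-methylpent-2-en-1-ol
Product: 4 (E)-5-(tert-butyldimethylsilyloxy)-1-(4-methoxybenzyloxy)-3-methylpent-2-ene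
Conditions: NaH, 4-methoxybenzyl chloride, Bu4NI (cat.), THF/DMF, 0 °C to rt
Reagents that add atoms: 4-methoxybenzyl chloride COc1ccc(CCl)cc1
Why: Williamson etherification of the primary allylic alkoxide with the benzylic chloride should proceed without touching the silyl ether or the olefin geometry.

Step 3
Reactants: 4 (E)-5-(tert-butyldimethylsilyloxy)-1-(4-methoxybenzyloxy)-3-methylpent-2-ene
Product: 5 (E)-5-(4-methoxybenzyloxy)-3-methylpent-3-en-1-ol
Conditions: Bu4NF, THF, 0 °C to rt
Reagents that add atoms: none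
Why: Fluoride-mediated silyl ether cleavage is selective for the Si–O bond and leaves the 4-methoxybenzyl ether intact.

Step 4
Reactants: 5 (E)-5-(4-methoxybenzyloxy)-3-methylpent-3-en-1-ol
Product: 6 (E)-5-iodo-1-(4-methoxybenzyloxy)-3-methylpent-2-ene
Conditions: I2, PPh3, imidazole, CH2Cl2, 0 °C
Reagents that add atoms: iodine II
Why: Appel-type iodination converts the primary alcohol into the iodide by SN2 displacement of an alkoxyphosphonium ion under buffered conditions that spare the benzyl ether.

**Tether fragment (C2–C6 plus the temporary formyl carbon)**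

Step 5
Reactants: 7 (tert-butyldimethylsilyloxy)acetaldehyde
Product: 8 rac-1-(tert-butyldimethylsilyloxy)-4-methylpent-3-en-2-ol
Conditions: 2-methyl-1-propenylmagnesium bromide, THF, −78 to 0 °C
Reagents that add atoms: 2-methyl-1-propenylmagnesium bromide CC(C)=C[Mg]Br
Why: Grignard 1,2-addition to the aldehyde gives the secondary allylic alcohol, whose racemic carbinol centre is destroyed in the next step.

Step 6
Reactants: 8 rac-1-(tert-butyldimethylsilyloxy)-4-methylpent-3-en-2-ol
Product: 10 ethyl (E)-6-(tert-butyldimethylsilyloxy)-3,3-dimethylhex-4-enoate, via mixed ketene acetal 9 (not isolated)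
Conditions: MeC(OEt)3 (excess), EtCO2H (cat.), 140 °C, removal of EtOH
Reagents that add atoms: triethyl orthoacetate CCOC(C)(OCC)OCC
Why: Johnson–Claisen rearrangement through a chair transition state with the silyloxymethyl group equatorial should create the C4 quaternary carbon with its geminal methyls and the (E)-C5=C6 olefin in one operation.

Step 7
Reactants: 10 ethyl (E)-6-(tert-butyldimethylsilyloxy)-3,3-dimethylhex-4-enoate
Product: 11 (E)-6-(tert-butyldimethylsilyloxy)-3,3-dimethylhex-4-en-1-ol
Conditions: LiAlH4, Et2O, 0 °C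
Reagents that add atoms: none
Why: Hydride reduction of the ester to the primary alcohol leaves the isolated olefin and the silyl ether untouched.

Step 8
Reactants: 11 (E)-6-(tert-butyldimethylsilyloxy)-3,3-dimethylhex-4-en-1-ol
Product: 12 (E)-1-(tert-butyldimethylsilyloxy)-6-iodo-4,4-dimethylhex-2-ene
Conditions: I2, PPh3, imidazole, CH2Cl2, 0 °C
Reagents that add atoms: iodine II
Why: Appel-type iodination of the unhindered primary alcohol proceeds by SN2 displacement and is compatible with the allylic silyl ether in the presence of imidazole.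

**Assembly of the acyclic precursor**

Step 9
Reactants: 13 methyl acetoacetate; 6 (E)-5-iodo-1-(4-methoxybenzyloxy)-3-methylpent-2-ene
Product: 14 methyl (E)-2-acetyl-7-(4-methoxybenzyloxy)-5-methylhept-5-enoate (racemic at C2)
Conditions: K2CO3, acetone, reflux (13 in excess)
Reagents that add atoms: none
Why: Acetoacetic ester alkylation by SN2 C-alkylation of the soft potassium enolate joins C9 to C11, excess acetoacetate suppresses dialkylation, and the racemic α-centre becomes sp2 in step 11.

Step 10
Reactants: 14 methyl (E)-2-acetyl-7-(4-methoxybenzyloxy)-5-methylhept-5-enoate; 12 (E)-1-(tert-butyldimethylsilyloxy)-6-iodo-4,4-dimethylhex-2-ene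
Product: 15 methyl (E)-10-(tert-butyldimethylsilyloxy)-2-[(E)-5-(4-methoxybenzyloxy)-3-methylpent-3-enyl]-7,7-dimethyl-3-oxodec-8-enoate (racemic at C2)
Conditions: NaH, THF, 0 °C; n-BuLi, 0 °C; then 12, 0 °C to rt; aqueous quench
Reagents that add atoms: none
Why: γ-Alkylation of the acetoacetate dianion occurs at the more basic terminal carbanion and joins C1 to C2 by SN2 reaction with the primary iodide.

Step 11
Reactants: 15 methyl (E)-10-(tert-butyldimethylsilyloxy)-2-[(E)-5-(4-methoxybenzyloxy)-3-methylpent-3-enyl]-7,7-dimethyl-3-oxodec-8-enoate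
Product: 16 methyl (2Z,8E)-10-(tert-butyldimethylsilyloxy)-2-[(E)-5-(4-methoxybenzyloxy)-3-methylpent-3-enyl]-7,7-dimethyl-3-(trifluoromethylsulfonyloxy)deca-2,8-dienoate
Conditions: saturated aqueous LiOH, Tf2O, toluene, 5 °C
Reagents that add atoms: triflic anhydride O=S(=O)(OS(=O)(=O)C(F)(F)F)C(F)(F)F
Why: O-Triflation of the chelated lithium enolate, in which the two oxygens are held cis, should give the (Z)-enol triflate and so fix the geometry of the future C9=C10 diene bond.

Step 12
Reactants: 16 methyl (2Z,8E)-10-(tert-butyldimethylsilyloxy)-2-[(E)-5-(4-methoxybenzyloxy)-3-methylpent-3-enyl]-7,7-dimethyl-3-(trifluoromethylsulfonyloxy)deca-2,8-dienoate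
Product: 17 methyl (2E,8E)-10-(tert-butyldimethylsilyloxy)-2-[(E)-5-(4-methoxybenzyloxy)-3-methylpent-3-enyl]-3,7,7-trimethyldeca-2,8-dienoate
Conditions: MeZnCl, Pd(PPh3)4 (cat.), THF, rt to 50 °C
Reagents that add atoms: methylzinc chloride C[Zn]Cl
Why: Negishi cross-coupling (oxidative addition of zerovalent palladium to the enol triflate, transmetalation, reductive elimination) proceeds with retention of olefin geometry and places the C20 methyl cis to the ester carbon C8.

Step 13
Reactants: 17 methyl (2E,8E)-10-(tert-butyldimethylsilyloxy)-2-[(E)-5-(4-methoxybenzyloxy)-3-methylpent-3-enyl]-3,7,7-trimethyldeca-2,8-dienoate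
Product: 18 (2E,8E)-1-(tert-butyldimethylsilyloxy)-10-methoxy-9-[(E)-5-(4-methoxybenzyloxy)-3-methylpent-3-enyl]-4,4,8-trimethylundeca-2,8,10-triene
Conditions: Tebbe reagent Cp2Ti(CH2)(Cl)AlMe2, pyridine (cat.), THF/toluene, −40 °C to rt; aqueous NaOH quench, basic alumina
Reagents that add atoms: Tebbe reagent C[Al-]1(C)C[Ti](C2C=CC=C2)(C2C=CC=C2)[Cl+]1
Why: Tebbe methylenation converts the ester carbonyl into the methyl enol ether through an oxatitanacyclobutane, creating C7 and the 2-methoxy-1,3-diene without affecting the ethers.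

Step 14
Reactants: 18 (2E,8E)-1-(tert-butyldimethylsilyloxy)-10-methoxy-9-[(E)-5-(4-methoxybenzyloxy)-3-methylpent-3-enyl]-4,4,8-trimethylundeca-2,8,10-triene
Product: 19 (2E,8E)-10-methoxy-9-[(E)-5-(4-methoxybenzyloxy)-3-methylpent-3-enyl]-4,4,8-trimethylundeca-2,8,10-trien-1-ol
Conditions: Bu4NF, THF, 0 °C; Et3N-deactivated silica
Reagents that add atoms: none
Why: Fluoride-mediated silyl ether cleavage under non-acidic conditions preserves the dienol ether and the 4-methoxybenzyl ether.

Step 15
Reactants: 19 (2E,8E)-10-methoxy-9-[(E)-5-(4-methoxybenzyloxy)-3-methylpent-3-enyl]-4,4,8-trimethylundeca-2,8,10-trien-1-ol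
Product: 20 (2E,8E)-10-methoxy-9-[(E)-5-(4-methoxybenzyloxy)-3-methylpent-3-enyl]-4,4,8-trimethylundeca-2,8,10-trienal
Conditions: MnO2 (activated, excess), solid NaHCO3, CH2Cl2, rt; used at once
Reagents that add atoms: none
Why: MnO2 oxidises the allylic alcohol chemoselectively to the (E)-enal under neutral heterogeneous conditions that the dienol ether tolerates.

**Key step and completion**

Step 16
Reactants: 20 (2E,8E)-10-methoxy-9-[(E)-5-(4-methoxybenzyloxy)-3-methylpent-3-enyl]-4,4,8-trimethylundeca-2,8,10-trienal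
Product: 22 15-(4-methoxybenzyloxy)-8-oxo-17-norlabd-13E-ene-6α-carbaldehyde, via enol ether cycloadduct 21 (not isolated)
Conditions: oxazaborolidinium triflimide catalyst [from α,α-diphenylprolinol, tri-o-tolylboroxine and HNTf2] (20 mol %) of the enantiomeric series that gives 21, CH2Cl2, −78 to −20 °C; then 1 M HCl, THF, 0 °C
Reagents that add atoms: water O
Why: The oxazaborolidinium ion binds the formyl group of the (E)-enal and lowers its LUMO so that the 2-methoxydiene C7=C8–C9=C10 adds suprafacially across C5=C6 in a concerted, asynchronous normal-demand [4+2] cycloaddition, the closest known reaction type being the cationic-oxazaborolidine-catalysed intramolecular Diels–Alder reaction of 2,7,9-trienals (1,3,8-nonatriene class). Ring B is closed by the cycloaddition itself (C6–C7 and C5–C10), and ring A is closed by the same C5–C10 bond through the C1–C4 tether in the fused (type 1) mode, the bridged mode being out of reach of a four-carbon tether. The trans relationship of H-5 and the C10 methyl should follow from the formyl-endo, tether-anti transition state of the (E)-dienophile together with the (E)-C9=C10 geometry, which puts the tether outside and the methyl inside; the transient C6 centre follows the same endo rule. The absolute configuration at C5 and C10 (5α-H, 10β-methyl) is set by the catalyst, which shields one face of the bound enal, and C9 is then set by axial protonation of the enol ether on the α face anti to the angular methyl, which is also the thermodynamic outcome (equatorial side chain). The step needs endo and facial selectivity and enough reactivity to join the neopentyl-type C5 to the fully substituted C10: the cationic catalyst gives strong activation, the C4 geminal methyls favour the folded tether (Thorpe–Ingold effect), and the 8-methoxy group destabilises the s-trans diene so that the s-cis form is populated despite the inside methyl.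

Step 17
Reactants: 22 15-(4-methoxybenzyloxy)-8-oxo-17-norlabd-13E-ene-6α-carbaldehyde
Product: 23 15-(4-methoxybenzyloxy)-17-norlabd-13E-en-8-one
Conditions: RhCl(PPh3)3 (1.1 equiv), PhCN, 130 °C
Reagents that add atoms: none
Why: Tsuji–Wilkinson decarbonylation (oxidative addition of the formyl C–H bond, CO extrusion, reductive elimination) replaces the C6 formyl group by hydrogen and removes the now superfluous C6 stereocentre while the ketone is inert.

Step 18
Reactants: 23 15-(4-methoxybenzyloxy)-17-norlabd-13E-en-8-one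
Product: 24 15-(4-methoxybenzyloxy)-17-norlabda-7,13E-dien-8-yl trifluoromethanesulfonate
Conditions: KN(SiMe3)2, THF, −78 °C; then PhNTf2, −78 to 0 °C
Reagents that add atoms: N-phenylbis(trifluoromethanesulfonimide) O=S(=O)(N(c1ccccc1)S(=O)(=O)C(F)(F)F)C(F)(F)F
Why: Kinetic deprotonation by the bulky amide at the less hindered C7 methylene (C9 is a neopentyl-type methine) followed by O-sulfonylation gives the C7=C8 enol triflate regioselectively and leaves C9 untouched.

Step 19
Reactants: 24 15-(4-methoxybenzyloxy)-17-norlabda-7,13E-dien-8-yl trifluoromethanesulfonate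
Product: 25 15-(4-methoxybenzyloxy)labda-7,13E-dien-17-oic acid
Conditions: Pd(OAc)2 (cat.), dppp, CO (1 atm), Et3N, DMF/H2O, 60 °C; acidic work-up
Reagents that add atoms: carbon monoxide [C-]#[O+]; water O
Why: Palladium-catalysed hydroxycarbonylation (oxidative addition to the enol triflate, CO insertion, hydrolysis of the acylpalladium species) installs C17 as the conjugated acid with the olefin fixed at C7=C8.

Step 20
Reactants: 25 15-(4-methoxybenzyloxy)labda-7,13E-dien-17-oic acid
Product: 26 15-hydroxylabda-7,13E-dien-17-oic acid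
Conditions: DDQ, CH2Cl2/pH 7 buffer, 0 °C
Reagents that add atoms: none
Why: Oxidative cleavage of the 4-methoxybenzyl ether by DDQ (hydride abstraction, hydrolysis of the oxocarbenium ion) frees the C15 allylic alcohol without affecting the olefins or the acid.

Step 21
Reactants: 26 15-hydroxylabda-7,13E-dien-17-oic acid
Product: 27 15-(isobutyryloxy)labda-7,13E-dien-17-oic acid (CNP0191003.1)
Conditions: isobutyric anhydride, DMAP (cat.), pyridine, CH2Cl2, 0 °C to rt; then aqueous NaHCO3/THF, acidify to pH 3
Reagents that add atoms: isobutyric anhydride CC(C)C(=O)OC(=O)C(C)C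
Why: DMAP-catalysed acylation esterifies the primary allylic alcohol, and any mixed anhydride formed at the hindered C17 acid is hydrolysed back during the bicarbonate work-up.

**Compound list**

1 | 4-(tert-butyldimethylsilyloxy)but-1-yne | C#CCCO[Si](C)(C)C(C)(C)C | starting material
2 | (E)-[4-(tert-butyldimethylsilyloxy)-2-methylbut-1-enyl]dimethylalane | C/C(=C\[Al](C)C)CCO[Si](C)(C)C(C)(C)C | intermediate
3 | (E)-5-(tert-butyldimethylsilyloxy)-3-methylpent-2-en-1-ol | C/C(=C\CO)CCO[Si](C)(C)C(C)(C)C | intermediate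
4 | (E)-5-(tert-butyldimethylsilyloxy)-1-(4-methoxybenzyloxy)-3-methylpent-2-ene | C/C(=C\COCc1ccc(OC)cc1)CCO[Si](C)(C)C(C)(C)C | intermediate
5 | (E)-5-(4-methoxybenzyloxy)-3-methylpent-3-en-1-ol | C/C(=C\COCc1ccc(OC)cc1)CCO | intermediate
6 | (E)-5-iodo-1-(4-methoxybenzyloxy)-3-methylpent-2-ene | C/C(=C\COCc1ccc(OC)cc1)CCI | intermediate
7 | (tert-butyldimethylsilyloxy)acetaldehyde | O=CCO[Si](C)(C)C(C)(C)C | starting material
8 | rac-1-(tert-butyldimethylsilyloxy)-4-methylpent-3-en-2-ol | CC(C)=CC(O)CO[Si](C)(C)C(C)(C)C | intermediate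
9 | mixed ketene acetal (1-ethoxyvinyl ether of 8) | C=C(OCC)OC(CO[Si](C)(C)C(C)(C)C)C=C(C)C | intermediate
10 | ethyl (E)-6-(tert-butyldimethylsilyloxy)-3,3-dimethylhex-4-enoate | CCOC(=O)CC(C)(C)/C=C/CO[Si](C)(C)C(C)(C)C | intermediate
11 | (E)-6-(tert-butyldimethylsilyloxy)-3,3-dimethylhex-4-en-1-ol | OCCC(C)(C)/C=C/CO[Si](C)(C)C(C)(C)C | intermediate
12 | (E)-1-(tert-butyldimethylsilyloxy)-6-iodo-4,4-dimethylhex-2-ene | ICCC(C)(C)/C=C/CO[Si](C)(C)C(C)(C)C | intermediate
13 | methyl acetoacetate | COC(=O)CC(C)=O | starting material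
14 | methyl (E)-2-acetyl-7-(4-methoxybenzyloxy)-5-methylhept-5-enoate, racemic at C2 | COC(=O)C(CC/C(C)=C/COCc1ccc(OC)cc1)C(C)=O | intermediate
15 | methyl (E)-10-(tert-butyldimethylsilyloxy)-2-[(E)-5-(4-methoxybenzyloxy)-3-methylpent-3-enyl]-7,7-dimethyl-3-oxodec-8-enoate, racemic at C2 | COC(=O)C(CC/C(C)=C/COCc1ccc(OC)cc1)C(=O)CCCC(C)(C)/C=C/CO[Si](C)(C)C(C)(C)C | intermediate
16 | (2Z,8E)-enol triflate of 15 (triflate cis to the ester) | COC(=O)/C(CC/C(C)=C/COCc1ccc(OC)cc1)=C(\OS(=O)(=O)C(F)(F)F)CCCC(C)(C)/C=C/CO[Si](C)(C)C(C)(C)C | intermediate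
17 | methyl (2E,8E)-10-(tert-butyldimethylsilyloxy)-2-[(E)-5-(4-methoxybenzyloxy)-3-methylpent-3-enyl]-3,7,7-trimethyldeca-2,8-dienoate (3-methyl cis to the ester) | COC(=O)/C(CC/C(C)=C/COCc1ccc(OC)cc1)=C(\C)CCCC(C)(C)/C=C/CO[Si](C)(C)C(C)(C)C | intermediate
18 | (2E,8E)-1-(tert-butyldimethylsilyloxy)-10-methoxy-9-[(E)-5-(4-methoxybenzyloxy)-3-methylpent-3-enyl]-4,4,8-trimethylundeca-2,8,10-triene | C=C(OC)/C(CC/C(C)=C/COCc1ccc(OC)cc1)=C(\C)CCCC(C)(C)/C=C/CO[Si](C)(C)C(C)(C)C | intermediate
19 | (2E,8E)-10-methoxy-9-[(E)-5-(4-methoxybenzyloxy)-3-methylpent-3-enyl]-4,4,8-trimethylundeca-2,8,10-trien-1-ol | C=C(OC)/C(CC/C(C)=C/COCc1ccc(OC)cc1)=C(\C)CCCC(C)(C)/C=C/CO | intermediate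
20 | (2E,8E)-10-methoxy-9-[(E)-5-(4-methoxybenzyloxy)-3-methylpent-3-enyl]-4,4,8-trimethylundeca-2,8,10-trienal | C=C(OC)/C(CC/C(C)=C/COCc1ccc(OC)cc1)=C(\C)CCCC(C)(C)/C=C/C=O | intermediate
21 | 8-methoxy-15-(4-methoxybenzyloxy)-17-norlabda-8,13E-diene-6α-carbaldehyde (5α-H, 10β-methyl) | C/C(=C\COCc1ccc(OC)cc1)CCC1=C(OC)C[C@H](C=O)[C@H]2C(C)(C)CCC[C@]12C | intermediate
22 | 15-(4-methoxybenzyloxy)-8-oxo-17-norlabd-13E-ene-6α-carbaldehyde (5α-H, 9α-H, 10β-methyl) | C/C(=C\COCc1ccc(OC)cc1)CC[C@H]1C(=O)C[C@H](C=O)[C@H]2C(C)(C)CCC[C@]12C | intermediate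
23 | 15-(4-methoxybenzyloxy)-17-norlabd-13E-en-8-one | C/C(=C\COCc1ccc(OC)cc1)CC[C@H]1C(=O)CC[C@H]2C(C)(C)CCC[C@]12C | intermediate
24 | 15-(4-methoxybenzyloxy)-17-norlabda-7,13E-dien-8-yl trifluoromethanesulfonate | C/C(=C\COCc1ccc(OC)cc1)CC[C@H]1C(OS(=O)(=O)C(F)(F)F)=CC[C@H]2C(C)(C)CCC[C@]12C | intermediate
25 | 15-(4-methoxybenzyloxy)labda-7,13E-dien-17-oic acid | C/C(=C\COCc1ccc(OC)cc1)CC[C@H]1C(C(=O)O)=CC[C@H]2C(C)(C)CCC[C@]12C | intermediate
26 | 15-hydroxylabda-7,13E-dien-17-oic acid | C/C(=C\CO)CC[C@H]1C(C(=O)O)=CC[C@H]2C(C)(C)CCC[C@]12C | intermediate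
27 | (5S,9R,10S)-15-(isobutyryloxy)labda-7,13E-dien-17-oic acid (CNP0191003.1) | C/C(=C\COC(=O)C(C)C)CC[C@H]1C(C(=O)O)=CC[C@H]2C(C)(C)CCC[C@]12C | target

**Totals.** Total step count: 21. Longest linear sequence: 17 steps (steps 1–4, then 9–21); the tether branch (steps 5–8) joins at step 10.

**Steps most likely to fail**

1. Step 16 (key step). The catalyst–aldehyde complex may not be reactive enough to join the congested C5 and C10 termini before the acid-labile dienol ether is protonated, and an uncatalysed or proton-catalysed pathway would erode facial selectivity. The fallback replaces catalyst control by a covalently bound auxiliary; it sets out from 20 and comes back at 22. Trienal 20 is oxidised under basic conditions (Ag2O, aqueous NaOH, THF/EtOH) to the trienoic acid F1, which is coupled (DCC, DMAP, CH2Cl2) with (S)-4-benzyl-2-oxazolidinone to the N-enoyl imide F2. Me2AlCl (CH2Cl2, −30 °C) should give the chelate-controlled endo cycloadduct, the enol ether imide F3 (not isolated), which 1 M HCl/THF converts on work-up to the keto imide F4, whose diastereomers can be separated. LiSEt (THF, 0 °C) gives the ethyl thioester F5, and Fukuyama reduction (Et3SiH, Pd/C, acetone) returns aldehyde 22. The antipode of the auxiliary is taken if the chelate model calls for it.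

2. Step 13. Methylenation of the hindered, conjugated ester may stall, or the methyl dienol ether may be lost by hydrolysis during isolation and the two following steps. The fallback makes a silyl dienol ether last, from a methyl ketone; it sets out from 17 and comes back at 22. Ester 17 is treated with Me3SiCH2Li (2.2 equiv, pentane/THF, 0 °C) to give the α-silyl ketone F6 (not isolated), which methanol converts to the methyl ketone F7. Bu4NF gives the hydroxy enone F8 and MnO2 the keto enal F9. Soft enolisation at the methyl group (i-Pr3SiOTf, Et3N, CH2Cl2, −78 °C) gives the 2-(triisopropylsilyloxy)diene trienal F10, which is cyclised under the catalyst conditions of step 16 to the silyl enol ether cycloadduct F11 (not isolated) and cleaved with HF·pyridine to 22.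

3. Step 17. β-Hydride elimination from the alkylrhodium intermediate may give ring olefins, rhodium hydride species may shift the side-chain double bond, or oxidative addition at the hindered formyl group may be sluggish. The fallback removes the carbon by radical decarboxylation; it sets out from 22 and comes back at 23. Pinnick oxidation (NaClO2, NaH2PO4, 2-methyl-2-butene, t-BuOH/H2O) gives the keto acid F12. N-Hydroxypyridine-2-thione, DCC and DMAP give the Barton ester F13, whose photolysis (visible light, t-BuSH, benzene, rt) should give 23 by reductive decarboxylation.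

Further compounds
F1 | step 16 | (2E,8E)-10-methoxy-9-[(E)-5-(4-methoxybenzyloxy)-3-methylpent-3-enyl]-4,4,8-trimethylundeca-2,8,10-trienoic acid | C=C(OC)/C(CC/C(C)=C/COCc1ccc(OC)cc1)=C(\C)CCCC(C)(C)/C=C/C(=O)O
F2 | step 16 | N-enoyl imide of F1 with (S)-4-benzyl-2-oxazolidinone | C=C(OC)/C(CC/C(C)=C/COCc1ccc(OC)cc1)=C(\C)CCCC(C)(C)/C=C/C(=O)N1[C@@H](Cc2ccccc2)COC1=O
F3 | step 16 | enol ether cycloadduct imide (8-methoxy-17-norlabda-8,13E-diene with the 6α-acyl oxazolidinone) | C/C(=C\COCc1ccc(OC)cc1)CCC1=C(OC)C[C@H](C(=O)N3[C@@H](Cc4ccccc4)COC3=O)[C@H]2C(C)(C)CCC[C@]12C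
F4 | step 16 | keto imide (8-oxo-17-norlabd-13E-ene with the 6α-acyl oxazolidinone) | C/C(=C\COCc1ccc(OC)cc1)CC[C@H]1C(=O)C[C@H](C(=O)N3[C@@H](Cc4ccccc4)COC3=O)[C@H]2C(C)(C)CCC[C@]12C
F5 | step 16 | S-ethyl 15-(4-methoxybenzyloxy)-8-oxo-17-norlabd-13E-ene-6α-carbothioate | C/C(=C\COCc1ccc(OC)cc1)CC[C@H]1C(=O)C[C@H](C(=O)SCC)[C@H]2C(C)(C)CCC[C@]12C
F6 | step 13 | α-(trimethylsilyl)methyl ketone from 17 | C[Si](C)(C)CC(=O)/C(CC/C(C)=C/COCc1ccc(OC)cc1)=C(\C)CCCC(C)(C)/C=C/CO[Si](C)(C)C(C)(C)C
F7 | step 13 | (3E,9E)-methyl ketone (acetyl in place of the ester of 17) | CC(=O)/C(CC/C(C)=C/COCc1ccc(OC)cc1)=C(\C)CCCC(C)(C)/C=C/CO[Si](C)(C)C(C)(C)C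
F8 | step 13 | hydroxy enone (desilylated F7) | CC(=O)/C(CC/C(C)=C/COCc1ccc(OC)cc1)=C(\C)CCCC(C)(C)/C=C/CO
F9 | step 13 | keto enal (allylic alcohol of F8 oxidised) | CC(=O)/C(CC/C(C)=C/COCc1ccc(OC)cc1)=C(\C)CCCC(C)(C)/C=C/C=O
F10 | step 13 | 2-(triisopropylsilyloxy)diene trienal (silyl analogue of 20) | C=C(O[Si](C(C)C)(C(C)C)C(C)C)/C(CC/C(C)=C/COCc1ccc(OC)cc1)=C(\C)CCCC(C)(C)/C=C/C=O
F11 | step 13 | silyl enol ether cycloadduct (silyl analogue of 21) | C/C(=C\COCc1ccc(OC)cc1)CCC1=C(O[Si](C(C)C)(C(C)C)C(C)C)C[C@H](C=O)[C@H]2C(C)(C)CCC[C@]12C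
F12 | step 17 | 15-(4-methoxybenzyloxy)-8-oxo-17-norlabd-13E-ene-6α-carboxylic acid | C/C(=C\COCc1ccc(OC)cc1)CC[C@H]1C(=O)C[C@H](C(=O)O)[C@H]2C(C)(C)CCC[C@]12C
F13 | step 17 | Barton ester of F12 (2-thioxopyridin-1-yl ester) | C/C(=C\COCc1ccc(OC)cc1)CC[C@H]1C(=O)C[C@H](C(=O)On3ccccc3=S)[C@H]2C(C)(C)CCC[C@]12C
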